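**Strategy**

The oxolane ring (O1, C2 bearing the alkenyl chain, C3H2, C4–OH, C5(CH3)2) is cut across C3–C4 and O1–C2, leading back to a terminal 1,3-diene and a masked 2-silyloxy-2-methylpropanal. In one operation TiCl4 opens a chiral 1,3-dioxane acetal, the diene terminus forms C3–C4 with inversion at the acetal carbon, and the silyl ether oxygen closes O1–C2 onto the allyl cation (formal [3+2] annulation). The step exploits two features: C2 is allylic to the side-chain alkene C(CH3)=CH, and C4(OH)–C5(CH3)2–O1 is a latent α-oxy aldehyde. The precursors are a triene ester from methyl geranate and a (2R,4R)-pentane-2,4-diol acetal, whose dioxane ring, absent from the target, sets C4 and is cleaved afterwards.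

Key step: step 5

Remark: methyl geranate is taken as the pure (2E)-isomer, and the sense of induction in steps 5 and 10 is assigned from the usual selectivity models for the chiral acetal template and the chiral phosphoric acid; the antipodal diol or acid would be used if the sense proved opposite.

**Route**

Step 1
Reactants: 1 methyl (2E)-3,7-dimethylocta-2,6-dienoate (methyl geranate)
Product: 2 methyl (2E,6E)-3,7-dimethyl-8-oxoocta-2,6-dienoate
Conditions: SeO2 (1.2 equiv), EtOH, reflux
Reagents that add atoms: selenium dioxide O=[Se]=O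
Why: Riley allylic oxidation (ene reaction then [2,3]-sigmatropic shift) should attack only the electron-rich trisubstituted alkene at its (E)-methyl group and carry it on to the (E)-enal, leaving the electron-poor enoate untouched.

Step 2
Reactants: 2 methyl (2E,6E)-3,7-dimethyl-8-oxoocta-2,6-dienoate
Product: 3 methyl (2E,6E)-3,7-dimethylnona-2,6,8-trienoate
Conditions: Ph3PCH3Br, n-BuLi, THF, 0 °C; then 2, −78 °C to 0 °C
Reagents that add atoms: methyltriphenylphosphonium bromide C[P+](c1ccccc1)(c1ccccc1)c1ccccc1.[Br-]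
Why: Wittig methylenation of the aldehyde by the non-stabilised ylide is much faster than attack on the conjugated ester and leaves both trisubstituted alkenes (E).

Step 3
Reactants: 4 1,1-dimethoxypropan-2-one
Product: 6 [(1,1-dimethoxy-2-methylpropan-2-yl)oxy]triethylsilane, via magnesium alkoxide 5 (not isolated)
Conditions: MeMgBr, Et2O, 0 °C; then TESOTf, 0 °C to rt
Reagents that add atoms: methylmagnesium bromide C[Mg]Br; triethylsilyl trifluoromethanesulfonate CC[Si](CC)(CC)OS(=O)(=O)C(F)(F)F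
Why: Grignard addition to the ketone gives the tertiary magnesium alkoxide, which is O-silylated in the same flask by the silyl triflate.

Step 4
Reactants: 6 [(1,1-dimethoxy-2-methylpropan-2-yl)oxy]triethylsilane; 7 (2R,4R)-pentane-2,4-diol
Product: 8 triethyl{[2-((4R,6R)-4,6-dimethyl-1,3-dioxan-2-yl)propan-2-yl]oxy}silane
Conditions: PPTS (cat.), toluene, 80 °C, 4 Å molecular sieves (removal of MeOH)
Reagents that add atoms: none
Why: Acid-catalysed transacetalisation is driven by removal of methanol and gives the trans-4,6-dimethyl-1,3-dioxane, whose acetal carbon is not a stereocentre because the diol is C2-symmetric.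

Step 5
Reactants: 3 methyl (2E,6E)-3,7-dimethylnona-2,6,8-trienoate; 8 triethyl{[2-((4R,6R)-4,6-dimethyl-1,3-dioxan-2-yl)propan-2-yl]oxy}silane
Product: 10 methyl (2E,6E)-7-[(2S,4S)-4-{[(2R,4R)-4-hydroxypentan-2-yl]oxy}-5,5-dimethyloxolan-2-yl]-3-methylocta-2,6-dienoate, via allyl-cation titanate 9 (not isolated)
Conditions: TiCl4 (2.5 equiv), 2,6-di-tert-butyl-4-methylpyridine (0.3 equiv), CH2Cl2, −78 °C; aq. NaHCO3
Reagents that add atoms: none
Why: Proposed new method: TiCl4 complexes the acetal oxygen next to the axial methyl of 8 and the unsubstituted diene terminus of 3 displaces it with inversion (Prins-type opening of a chiral pentane-2,4-diol acetal), forming C3–C4 and the allyl cation 9; the tertiary silyl ether oxygen then adds to the cation terminus and the silyloxonium ion loses Et3Si to chloride, forming O1–C2. The closest known reaction types are the TiCl4-mediated coupling of such chiral acetals with alkenes and allylsilanes and the Lewis acid-promoted formal [3+2] annulation of α-silyloxy aldehydes with styrenes to oxolan-3-ols, a 1,3-diene partner being the untested element. The oxolane closes in the 5-exo-trig mode onto the allyl cation. C4 should become (S) under control of the (4R,6R)-dioxane template (anti attack on the C–O bond whose cleavage relieves the axial methyl), and C2 should become (S) relative to C4 because closure passes through an envelope with the C4 ether and the alkenyl group pseudo-equatorial while the cation is ion-paired on the face of the titanium alkoxide tether, which should give the 2,4-cis ring. The step needs attack by the diene terminus only, five-membered closure and no [4+2] adduct: the conjugated ester deactivates the other trisubstituted alkene, the alkylated acetal oxygen cannot close a dihydropyran, the seven-membered alternative is slower, and chloride capture of the cation is reversible under TiCl4.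

Step 6
Reactants: 10 methyl (2E,6E)-7-[(2S,4S)-4-{[(2R,4R)-4-hydroxypentan-2-yl]oxy}-5,5-dimethyloxolan-2-yl]-3-methylocta-2,6-dienoate
Product: 12 methyl (2E,6E)-7-[(2S,4S)-4-hydroxy-5,5-dimethyloxolan-2-yl]-3-methylocta-2,6-dienoate, via β-alkoxy ketone 11 (not isolated)
Conditions: Dess–Martin periodinane, NaHCO3, CH2Cl2, rt; then MeOH, K2CO3, rt
Reagents that add atoms: none
Why: Dess–Martin oxidation turns the auxiliary carbinol into a β-alkoxy ketone, from which base expels the oxolane alkoxide by E1cB elimination (the standard removal of this template), leaving both ring stereocentres and the methyl ester untouched.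

Step 7
Reactants: 12 methyl (2E,6E)-7-[(2S,4S)-4-hydroxy-5,5-dimethyloxolan-2-yl]-3-methylocta-2,6-dienoate
Product: 13 methyl (2E,6E)-7-{(2S,4S)-4-[(tert-butyldimethylsilyl)oxy]-5,5-dimethyloxolan-2-yl}-3-methylocta-2,6-dienoate
Conditions: TBSOTf, 2,6-lutidine, CH2Cl2, 0 °C
Reagents that add atoms: tert-butyldimethylsilyl trifluoromethanesulfonate CC(C)(C)[Si](C)(C)OS(=O)(=O)C(F)(F)F
Why: Silylation of the hindered secondary alcohol with the silyl triflate masks the ring hydroxyl through the organometallic steps and the later acetylation.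

Step 8
Reactants: 13 methyl (2E,6E)-7-{(2S,4S)-4-[(tert-butyldimethylsilyl)oxy]-5,5-dimethyloxolan-2-yl}-3-methylocta-2,6-dienoate
Product: 14 (2E,6E)-7-{(2S,4S)-4-[(tert-butyldimethylsilyl)oxy]-5,5-dimethyloxolan-2-yl}-3-methylocta-2,6-dien-1-ol
Conditions: i-Bu2AlH (2.5 equiv), CH2Cl2, −78 °C; aq. potassium sodium tartrate
Reagents that add atoms: none
Why: 1,2-Reduction of the conjugated ester by the aluminium hydride should give the (E)-allylic alcohol without touching the silyl ether or the alkenes.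

Step 9
Reactants: 14 (2E,6E)-7-{(2S,4S)-4-[(tert-butyldimethylsilyl)oxy]-5,5-dimethyloxolan-2-yl}-3-methylocta-2,6-dien-1-ol
Product: 15 (2E,6E)-7-{(2S,4S)-4-[(tert-butyldimethylsilyl)oxy]-5,5-dimethyloxolan-2-yl}-3-methylocta-2,6-dienal
Conditions: MnO2, CH2Cl2, rt
Reagents that add atoms: none
Why: MnO2 oxidises the allylic alcohol selectively to the (E)-enal without isomerising the double bond.

Step 10
Reactants: 15 (2E,6E)-7-{(2S,4S)-4-[(tert-butyldimethylsilyl)oxy]-5,5-dimethyloxolan-2-yl}-3-methylocta-2,6-dienal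
Product: 16 (4S,5E,9E)-10-{(2S,4S)-4-[(tert-butyldimethylsilyl)oxy]-5,5-dimethyloxolan-2-yl}-6-methylundeca-5,9-dien-1-yn-4-ol
Conditions: allenylboronic acid pinacol ester, (S)-TRIP phosphoric acid (5 mol %), 4 Å molecular sieves, toluene, −20 °C
Reagents that add atoms: allenylboronic acid pinacol ester C=C=CB1OC(C)(C)C(C)(C)O1
Why: Chiral phosphoric acid-catalysed propargylation through a closed six-membered transition state should set the (S)-carbinol under catalyst control (sense assigned from aryl and alkenyl aldehydes with this acid family), the remote oxolane centres exerting no influence.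

Step 11
Reactants: 17 2-hydroxy-3-methylbenzaldehyde
Product: 19 2,5-dihydroxy-3-methylbenzaldehyde, via aryl sulfate 18 (not isolated)
Conditions: K2S2O8, NaOH (aq), 0 °C to rt; then HCl (aq), 80 °C
Reagents that add atoms: potassium peroxodisulfate [K+].[K+].[O-]S(=O)(=O)OOS(=O)(=O)[O-]
Why: Elbs persulfate oxidation hydroxylates the phenolate at the only free para position via the aryl sulfate, which acid then hydrolyses.

Step 12
Reactants: 19 2,5-dihydroxy-3-methylbenzaldehyde
Product: 20 2,5-bis[(tert-butyldimethylsilyl)oxy]-3-methylbenzaldehyde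
Conditions: TBSCl, imidazole, DMF, 40 °C
Reagents that add atoms: tert-butyldimethylsilyl chloride CC(C)(C)[Si](C)(C)Cl
Why: Imidazole-assisted silylation of both phenols protects the hydroquinone in a form that the final fluoride step removes.

Step 13
Reactants: 20 2,5-bis[(tert-butyldimethylsilyl)oxy]-3-methylbenzaldehyde
Product: 21 {2,5-bis[(tert-butyldimethylsilyl)oxy]-3-methylphenyl}methanol
Conditions: i-Bu2AlH, CH2Cl2, −78 °C; aq. potassium sodium tartrate
Reagents that add atoms: none
Why: Hydride reduction at low temperature through a neutral aluminium alkoxide should avoid phenol-to-benzyl silyl migration.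

Step 14
Reactants: 21 {2,5-bis[(tert-butyldimethylsilyl)oxy]-3-methylphenyl}methanol
Product: 22 2,5-bis[(tert-butyldimethylsilyl)oxy]-3-methylbenzyl chloride
Conditions: Ph3P, N-chlorosuccinimide, CH2Cl2, −20 °C to 0 °C
Reagents that add atoms: N-chlorosuccinimide O=C1CCC(=O)N1Cl
Why: Appel-type chlorination converts the benzylic alcohol into the chloride under neutral conditions that spare the aryl silyl ethers.

Step 15
Reactants: 16 (4S,5E,9E)-10-{(2S,4S)-4-[(tert-butyldimethylsilyl)oxy]-5,5-dimethyloxolan-2-yl}-6-methylundeca-5,9-dien-1-yn-4-ol; 22 2,5-bis[(tert-butyldimethylsilyl)oxy]-3-methylbenzyl chloride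
Product: 24 (2E,5S,6E,10E)-1-{2,5-bis[(tert-butyldimethylsilyl)oxy]-3-methylphenyl}-11-{(2S,4S)-4-[(tert-butyldimethylsilyl)oxy]-5,5-dimethyloxolan-2-yl}-3,7-dimethyldodeca-2,6,10-trien-5-ol, via alkenylalane 23 (not isolated)
Conditions: Me3Al (3 equiv), Cp2ZrCl2 (0.2 equiv), CH2Cl2, 0 °C to rt; then 22, Pd(PPh3)4 (5 mol %), THF, rt; aq. potassium sodium tartrate
Reagents that add atoms: trimethylaluminium C[Al](C)C
Why: Zirconium-catalysed syn-carboalumination (Negishi) of the terminal alkyne places methyl on the internal carbon and gives the (E)-alkenylalane, which is benzylated with retention by palladium-catalysed cross-coupling, fixing the (2E)-trisubstituted alkene.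

Step 16
Reactants: 24 (2E,5S,6E,10E)-1-{2,5-bis[(tert-butyldimethylsilyl)oxy]-3-methylphenyl}-11-{(2S,4S)-4-[(tert-butyldimethylsilyl)oxy]-5,5-dimethyloxolan-2-yl}-3,7-dimethyldodeca-2,6,10-trien-5-ol
Product: 25 (2E,5S,6E,10E)-1-{2,5-bis[(tert-butyldimethylsilyl)oxy]-3-methylphenyl}-11-{(2S,4S)-4-[(tert-butyldimethylsilyl)oxy]-5,5-dimethyloxolan-2-yl}-3,7-dimethyldodeca-2,6,10-trien-5-yl acetate
Conditions: Ac2O, Et3N, DMAP (cat.), CH2Cl2, 0 °C
Reagents that add atoms: acetic anhydride CC(=O)OC(C)=O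
Why: DMAP-catalysed acetylation of the only free hydroxyl installs the acetate with retention of configuration.

Step 17
Reactants: 25 (2E,5S,6E,10E)-1-{2,5-bis[(tert-butyldimethylsilyl)oxy]-3-methylphenyl}-11-{(2S,4S)-4-[(tert-butyldimethylsilyl)oxy]-5,5-dimethyloxolan-2-yl}-3,7-dimethyldodeca-2,6,10-trien-5-yl acetate
Product: 26 (2E,5S,6E,10E)-1-(2,5-dihydroxy-3-methylphenyl)-11-[(2S,4S)-4-hydroxy-5,5-dimethyloxolan-2-yl]-3,7-dimethyldodeca-2,6,10-trien-5-yl acetate
Conditions: HF·pyridine, pyridine, THF, 0 °C to rt, under argon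
Reagents that add atoms: none
Why: Pyridine-buffered fluoride desilylation should cleave the two aryl silyl ethers and the alkyl silyl ether while the allylic acetate and the alkenyl oxolane survive.

**Compound list**

1 | methyl (2E)-3,7-dimethylocta-2,6-dienoate (methyl geranate) | COC(=O)/C=C(\C)CCC=C(C)C | starting material
2 | methyl (2E,6E)-3,7-dimethyl-8-oxoocta-2,6-dienoate | COC(=O)/C=C(\C)CC/C=C(\C)C=O | intermediate
3 | methyl (2E,6E)-3,7-dimethylnona-2,6,8-trienoate | COC(=O)/C=C(\C)CC/C=C(\C)C=C | intermediate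
4 | 1,1-dimethoxypropan-2-one (pyruvaldehyde dimethyl acetal) | CC(=O)C(OC)OC | starting material
5 | bromomagnesium 1,1-dimethoxy-2-methylpropan-2-olate | CC(C)(O[Mg]Br)C(OC)OC | intermediate
6 | [(1,1-dimethoxy-2-methylpropan-2-yl)oxy]triethylsilane | CC[Si](CC)(CC)OC(C)(C)C(OC)OC | intermediate
7 | (2R,4R)-pentane-2,4-diol | C[C@@H](O)C[C@@H](C)O | starting material
8 | triethyl{[2-((4R,6R)-4,6-dimethyl-1,3-dioxan-2-yl)propan-2-yl]oxy}silane | C[C@@H]1C[C@@H](C)OC(C(C)(C)O[Si](CC)(CC)CC)O1 | intermediate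
9 | titanate-paired allyl cation formed after C3–C4 bond formation, ring not yet closed | COC(=O)/C=C(\C)CC/C=C(\C)[CH+]C[C@H](O[C@H](C)C[C@@H](C)O[Ti-](Cl)(Cl)(Cl)Cl)C(C)(C)O[Si](CC)(CC)CC | intermediate
10 | methyl (2E,6E)-7-[(2S,4S)-4-{[(2R,4R)-4-hydroxypentan-2-yl]oxy}-5,5-dimethyloxolan-2-yl]-3-methylocta-2,6-dienoate | COC(=O)/C=C(\C)CC/C=C(\C)[C@@H]1C[C@H](O[C@H](C)C[C@@H](C)O)C(C)(C)O1 | intermediate
11 | methyl (2E,6E)-7-[(2S,4S)-5,5-dimethyl-4-{[(2R)-4-oxopentan-2-yl]oxy}oxolan-2-yl]-3-methylocta-2,6-dienoate | COC(=O)/C=C(\C)CC/C=C(\C)[C@@H]1C[C@H](O[C@H](C)CC(C)=O)C(C)(C)O1 | intermediate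
12 | methyl (2E,6E)-7-[(2S,4S)-4-hydroxy-5,5-dimethyloxolan-2-yl]-3-methylocta-2,6-dienoate | COC(=O)/C=C(\C)CC/C=C(\C)[C@@H]1C[C@H](O)C(C)(C)O1 | intermediate
13 | methyl (2E,6E)-7-{(2S,4S)-4-[(tert-butyldimethylsilyl)oxy]-5,5-dimethyloxolan-2-yl}-3-methylocta-2,6-dienoate | COC(=O)/C=C(\C)CC/C=C(\C)[C@@H]1C[C@H](O[Si](C)(C)C(C)(C)C)C(C)(C)O1 | intermediate
14 | (2E,6E)-7-{(2S,4S)-4-[(tert-butyldimethylsilyl)oxy]-5,5-dimethyloxolan-2-yl}-3-methylocta-2,6-dien-1-ol | OC/C=C(\C)CC/C=C(\C)[C@@H]1C[C@H](O[Si](C)(C)C(C)(C)C)C(C)(C)O1 | intermediate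
15 | (2E,6E)-7-{(2S,4S)-4-[(tert-butyldimethylsilyl)oxy]-5,5-dimethyloxolan-2-yl}-3-methylocta-2,6-dienal | O=C/C=C(\C)CC/C=C(\C)[C@@H]1C[C@H](O[Si](C)(C)C(C)(C)C)C(C)(C)O1 | intermediate
16 | (4S,5E,9E)-10-{(2S,4S)-4-[(tert-butyldimethylsilyl)oxy]-5,5-dimethyloxolan-2-yl}-6-methylundeca-5,9-dien-1-yn-4-ol | C#CC[C@H](O)/C=C(\C)CC/C=C(\C)[C@@H]1C[C@H](O[Si](C)(C)C(C)(C)C)C(C)(C)O1 | intermediate
17 | 2-hydroxy-3-methylbenzaldehyde | Cc1cccc(C=O)c1O | starting material
18 | potassium 3-formyl-4-hydroxy-5-methylphenyl sulfate | Cc1cc(OS(=O)(=O)[O-])cc(C=O)c1O.[K+] | intermediate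
19 | 2,5-dihydroxy-3-methylbenzaldehyde | Cc1cc(O)cc(C=O)c1O | intermediate
20 | 2,5-bis[(tert-butyldimethylsilyl)oxy]-3-methylbenzaldehyde | Cc1cc(O[Si](C)(C)C(C)(C)C)cc(C=O)c1O[Si](C)(C)C(C)(C)C | intermediate
21 | {2,5-bis[(tert-butyldimethylsilyl)oxy]-3-methylphenyl}methanol | Cc1cc(O[Si](C)(C)C(C)(C)C)cc(CO)c1O[Si](C)(C)C(C)(C)C | intermediate
22 | 2,5-bis[(tert-butyldimethylsilyl)oxy]-3-methylbenzyl chloride | Cc1cc(O[Si](C)(C)C(C)(C)C)cc(CCl)c1O[Si](C)(C)C(C)(C)C | intermediate
23 | (E)-alkenyl(dimethyl)alane of 16 with the carbinol as its dimethylaluminium alkoxide | C[Al](C)/C=C(\C)C[C@H](O[Al](C)C)/C=C(\C)CC/C=C(\C)[C@@H]1C[C@H](O[Si](C)(C)C(C)(C)C)C(C)(C)O1 | intermediate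
24 | (2E,5S,6E,10E)-1-{2,5-bis[(tert-butyldimethylsilyl)oxy]-3-methylphenyl}-11-{(2S,4S)-4-[(tert-butyldimethylsilyl)oxy]-5,5-dimethyloxolan-2-yl}-3,7-dimethyldodeca-2,6,10-trien-5-ol | Cc1cc(O[Si](C)(C)C(C)(C)C)cc(C/C=C(\C)C[C@H](O)/C=C(\C)CC/C=C(\C)[C@@H]2C[C@H](O[Si](C)(C)C(C)(C)C)C(C)(C)O2)c1O[Si](C)(C)C(C)(C)C | intermediate
25 | (2E,5S,6E,10E)-1-{2,5-bis[(tert-butyldimethylsilyl)oxy]-3-methylphenyl}-11-{(2S,4S)-4-[(tert-butyldimethylsilyl)oxy]-5,5-dimethyloxolan-2-yl}-3,7-dimethyldodeca-2,6,10-trien-5-yl acetate | Cc1cc(O[Si](C)(C)C(C)(C)C)cc(C/C=C(\C)C[C@H](OC(C)=O)/C=C(\C)CC/C=C(\C)[C@@H]2C[C@H](O[Si](C)(C)C(C)(C)C)C(C)(C)O2)c1O[Si](C)(C)C(C)(C)C | intermediate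
26 | (2E,5S,6E,10E)-1-(2,5-dihydroxy-3-methylphenyl)-11-[(2S,4S)-4-hydroxy-5,5-dimethyloxolan-2-yl]-3,7-dimethyldodeca-2,6,10-trien-5-yl acetate | CC(=O)O[C@H](/C=C(\C)CC/C=C(\C)[C@@H]1C[C@H](O)C(C)(C)O1)C/C(C)=C/Cc1cc(O)cc(C)c1O | target

**Step count**

Total step count: 17. Longest linear sequence: 11 steps (from 1 through steps 1, 2, 5, 6, 7, 8, 9, 10, 15, 16, 17; the acetal branch through steps 3 and 4 is equally long).

**Steps most likely to fail**

1. Step 5 (Proposed new method). What may go wrong: ionisation of the acetal without capture by the diene, followed by a 1,2-methyl shift (α-ketol-type rearrangement); attack at the substituted diene terminus; cationic oligomerisation of the diene; or poor facial selectivity in the ring closure. The fallback uses known chemistry, still forms O1–C2 and C3–C4 in one operation, sets out from 2 and returns at 12. Wittig olefination of 2 with tert-butyl (triphenylphosphoranylidene)acetate gives the dienoate 1-tert-butyl 10-methyl (2E,4E,8E)-4,8-dimethyldeca-2,4,8-trienedioate F1. Treatment of F1 with methyl 2-hydroxy-2-methylpropanoate and NaH in THF effects an oxa-Michael addition followed by Dieckmann condensation and gives the racemic keto ester tert-butyl 5,5-dimethyl-2-[(2E,6E)-8-methoxy-6-methyl-8-oxoocta-2,6-dien-2-yl]-4-oxooxolane-3-carboxylate F2. Warming with p-TsOH in toluene removes the tert-butyl ester with decarboxylation and gives the racemic ketone methyl (2E,6E)-7-(5,5-dimethyl-4-oxooxolan-2-yl)-3-methylocta-2,6-dienoate F3. Corey–Bakshi–Shibata reduction with (R)-2-methyl-CBS-oxazaborolidine and BH3·SMe2 should reduce both enantiomers to the (4S)-carbinol under reagent control. Chromatography then separates the 2,4-cis alcohol 12 from the 2,4-trans diastereomer methyl (2E,6E)-7-[(2R,4S)-4-hydroxy-5,5-dimethyloxolan-2-yl]-3-methylocta-2,6-dienoate F4. This fallback gives up half of the material at the reduction stage.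

2. Step 15. What may go wrong: incomplete or regiorandom carbometalation, protonolysis of the alkenylalane, and slow transmetalation to palladium with the hindered, electron-rich benzylic chloride, leading to homocoupling or loss of the ortho silyl group. The fallback reverses the polarity of the coupling, sets out from 16 and 22 and returns at 24. The carboalumination of 16 is quenched with I2 to give the vinyl iodide (1E,4S,5E,9E)-10-{(2S,4S)-4-[(tert-butyldimethylsilyl)oxy]-5,5-dimethyloxolan-2-yl}-1-iodo-2,6-dimethylundeca-1,5,9-trien-4-ol F5. Chloride 22 is converted with Zn dust and LiCl in THF into {2,5-bis[(tert-butyldimethylsilyl)oxy]-3-methylbenzyl}zinc chloride F6. Negishi coupling of F5 with F6 under Pd(PPh3)4 in THF then gives 24.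

3. Step 10. What may go wrong: low enantiofacial selectivity with the β,β-disubstituted enal, slow turnover, or attack through the α-carbon of the boronate giving an allenyl carbinol. The fallback replaces catalyst-controlled addition by an oxidation–reduction sequence, sets out from 15 and returns at 16. Barbier addition of propargyl bromide and Zn to 15 gives, as a mixture of carbinol epimers, (5E,9E)-10-{(2S,4S)-4-[(tert-butyldimethylsilyl)oxy]-5,5-dimethyloxolan-2-yl}-6-methylundeca-5,9-dien-1-yn-4-ol F7. Dess–Martin oxidation gives the ynone (5E,9E)-10-{(2S,4S)-4-[(tert-butyldimethylsilyl)oxy]-5,5-dimethyloxolan-2-yl}-6-methylundeca-5,9-dien-1-yn-4-one F8. Corey–Bakshi–Shibata reduction with (R)-2-methyl-CBS-oxazaborolidine and catecholborane at −78 °C, with the alkenyl group as the large substituent, should then give 16.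

**Further compounds**

F1 | step 5 | 1-tert-butyl 10-methyl (2E,4E,8E)-4,8-dimethyldeca-2,4,8-trienedioate | COC(=O)/C=C(\C)CC/C=C(\C)/C=C/C(=O)OC(C)(C)C
F2 | step 5 | tert-butyl 5,5-dimethyl-2-[(2E,6E)-8-methoxy-6-methyl-8-oxoocta-2,6-dien-2-yl]-4-oxooxolane-3-carboxylate (racemic) | COC(=O)/C=C(\C)CC/C=C(\C)C1OC(C)(C)C(=O)C1C(=O)OC(C)(C)C
F3 | step 5 | methyl (2E,6E)-7-(5,5-dimethyl-4-oxooxolan-2-yl)-3-methylocta-2,6-dienoate (racemic) | COC(=O)/C=C(\C)CC/C=C(\C)C1CC(=O)C(C)(C)O1
F4 | step 5 | methyl (2E,6E)-7-[(2R,4S)-4-hydroxy-5,5-dimethyloxolan-2-yl]-3-methylocta-2,6-dienoate | COC(=O)/C=C(\C)CC/C=C(\C)[C@H]1C[C@H](O)C(C)(C)O1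
F5 | step 15 | (1E,4S,5E,9E)-10-{(2S,4S)-4-[(tert-butyldimethylsilyl)oxy]-5,5-dimethyloxolan-2-yl}-1-iodo-2,6-dimethylundeca-1,5,9-trien-4-ol | I/C=C(\C)C[C@H](O)/C=C(\C)CC/C=C(\C)[C@@H]1C[C@H](O[Si](C)(C)C(C)(C)C)C(C)(C)O1
F6 | step 15 | {2,5-bis[(tert-butyldimethylsilyl)oxy]-3-methylbenzyl}zinc chloride | Cc1cc(O[Si](C)(C)C(C)(C)C)cc(C[Zn]Cl)c1O[Si](C)(C)C(C)(C)C
F7 | step 10 | (5E,9E)-10-{(2S,4S)-4-[(tert-butyldimethylsilyl)oxy]-5,5-dimethyloxolan-2-yl}-6-methylundeca-5,9-dien-1-yn-4-ol, mixture of carbinol epimers | C#CCC(O)/C=C(\C)CC/C=C(\C)[C@@H]1C[C@H](O[Si](C)(C)C(C)(C)C)C(C)(C)O1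
F8 | step 10 | (5E,9E)-10-{(2S,4S)-4-[(tert-butyldimethylsilyl)oxy]-5,5-dimethyloxolan-2-yl}-6-methylundeca-5,9-dien-1-yn-4-one | C#CCC(=O)/C=C(\C)CC/C=C(\C)[C@@H]1C[C@H](O[Si](C)(C)C(C)(C)C)C(C)(C)O1
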